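Labdane numbering is used. Ring B is a cyclohexene whose only alkene, the tetrasubstituted C8=C9, lies opposite the bonds C5–C10 and C6–C7. This is the retron of a Diels–Alder reaction, and everything rests on cutting these two bonds. One intramolecular [4+2] cycloaddition of an acyclic precursor closes rings A and B, forms the ring-fusion bond C5–C10, creates quaternary C10 and the trans C5 methine, and places C8=C9. The precursor carries the C3 bromide (enamine-catalysed bromination), the C13 carbinol (from (R)-linalool), an E-configured C7=C8–C9=C10 diene, and a C5=C6 dienophile activated by a removable chiral N-acyloxazolidinone on C6.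

Key step: step 13

Assumption: the target is read as (3R,5S,10R,13R)-3-bromolabda-8,14-dien-13-ol (trans-decalin, equatorial bromine, C20 on C10, C17 on C8, C18/C19 on C4), and (R)-(−)-linalool of high enantiomeric purity is taken as commercial.

Step 1
Reactants: 1 (R)-(−)-linalool
Product: 2 (R)-linalool tert-butyldimethylsilyl ether
Conditions: TBSOTf, 2,6-lutidine, CH2Cl2, 0 °C
Reagents that add atoms: tert-butyldimethylsilyl triflate, CC(C)(C)[Si](C)(C)OS(=O)(=O)C(F)(F)F
Why: Silyl ether protection with the highly electrophilic silyl triflate masks the hindered tertiary alcohol against the Grignard, amide-base and aluminium reagents to come and leaves the chiral-pool stereocentre C13 untouched.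

Step 2
Reactants: 2 (R)-linalool tert-butyldimethylsilyl ether
Product: 3 (3R)-3-(tert-butyldimethylsilyloxy)-6-chloro-3,7-dimethylocta-1,7-diene (both C6 epimers)
Conditions: N-chlorosuccinimide, PhSeCl (5 mol %), CH2Cl2, rt
Reagents that add atoms: N-chlorosuccinimide, O=C1CCC(=O)N1Cl
Why: Selenium-catalysed ene-type allylic chlorination attacks only the electron-rich trisubstituted alkene and gives the transposed secondary allylic chloride with a terminal isopropenyl group (future C7, C8, C17), while the monosubstituted vinyl group is inert and the configuration at the C–Cl carbon is lost in step 7.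

Step 3
Reactants: 4 isobutyronitrile; 5 allyl bromide
Product: 7 2,2-dimethylpent-4-enenitrile, via lithiated isobutyronitrile 6 (not isolated)
Conditions: LiN(iPr)2, THF, −78 °C; then 5, −78 °C → rt
Reagents that add atoms: none
Why: SN2 alkylation of the nitrile-stabilised tertiary carbanion with an allylic bromide builds quaternary C4 with both methyl groups and stores C5 as a base-stable nitrile.

Step 4
Reactants: 7 2,2-dimethylpent-4-enenitrile
Product: 9 2,2-dimethyl-4-oxobutanenitrile, via ozonide 8 (not isolated)
Conditions: O3, CH2Cl2, −78 °C; then Me2S, −78 °C → rt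
Reagents that add atoms: ozone, [O-][O+]=O
Why: Ozonolysis with reductive work-up cleaves the only alkene to the C2 aldehyde, whose sole enolisable position is C3.

Step 5
Reactants: 9 2,2-dimethyl-4-oxobutanenitrile; 10 N-methoxy-N-methyl-2-(triphenylphosphoranylidene)acetamide
Product: 12 (2E,4R)-4-bromo-5-cyano-N-methoxy-N,5-dimethylhex-2-enamide, via (S)-α-bromo aldehyde 11 (not isolated)
Conditions: (S)-2-{bis[3,5-bis(trifluoromethyl)phenyl](trimethylsilyloxy)methyl}pyrrolidine (10 mol %), PhCO2H (10 mol %), 4,4-dibromo-2,6-di-tert-butylcyclohexa-2,5-dienone, CH2Cl2, −40 °C; then 10, −40 → 0 °C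
Reagents that add atoms: 4,4-dibromo-2,6-di-tert-butylcyclohexa-2,5-dien-1-one, CC(C)(C)C1=CC(Br)(Br)C=C(C(C)(C)C)C1=O
Why: In this enamine-catalysed α-bromination the E-enamine of 9 is brominated on the face opposite the bulky diaryl(silyloxy)methyl group, which sets C3 ((S) in 11, (R) once the CIP ranks of C2 and C4 swap), and the neutral stabilised ylide converts the labile aldehyde at once into the E-enamide by a Wittig reaction that adds C1 and C10.

Step 6
Reactants: 12 (2E,4R)-4-bromo-5-cyano-N-methoxy-N,5-dimethylhex-2-enamide
Product: 13 (4R)-4-bromo-5-cyano-N-methoxy-N,5-dimethylhexanamide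
Conditions: 2-nitrobenzenesulfonohydrazide (excess), Et3N, CH2Cl2, rt
Reagents that add atoms: none
Why: Diimide reduction transfers two hydrogen atoms concertedly to the only C=C bond, so the allylic C–Br bond is not hydrogenolysed, the nitrile is untouched and C3 is not epimerised.

Step 7
Reactants: 3 (3R)-3-(tert-butyldimethylsilyloxy)-6-chloro-3,7-dimethylocta-1,7-diene; 13 (4R)-4-bromo-5-cyano-N-methoxy-N,5-dimethylhexanamide
Product: 15 (3R,10R)-3-bromo-10-(tert-butyldimethylsilyloxy)-2,2,10-trimethyl-6-oxo-7-(prop-1-en-2-yl)dodec-11-enenitrile (both C7 epimers), via allylic Grignard reagent 14 (not isolated)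
Conditions: 3, Mg turnings, THF, 0 °C; then 13, THF, −78 °C; aq. NH4Cl
Reagents that add atoms: none
Why: The allylic Grignard reagent reacts through its γ-carbon (SE2′), so C9 bonds to the amide carbonyl C10 and the isopropenyl group is unveiled, the chelated tetrahedral adduct of the N-methoxy-N-methylamide stops the addition at the ketone, the hindered nitrile and bromide are inert at −78 °C, and the C9 mixture is erased in step 8.

Step 8
Reactants: 15 β,γ-unsaturated ketone
Product: 17 (3R,6Z,10R)-3-bromo-10-(tert-butyldimethylsilyloxy)-2,2,10-trimethyl-7-(prop-1-en-2-yl)-6-(trifluoromethylsulfonyloxy)dodeca-6,11-dienenitrile, via potassium dienolate 16 (not isolated)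
Conditions: KN(SiMe3)2 (0.98 equiv, slow addition), THF, −78 °C; then N-(5-chloro-2-pyridyl)bis(trifluoromethanesulfonimide), −78 → −20 °C
Reagents that add atoms: N-(5-chloro-2-pyridyl)bis(trifluoromethanesulfonimide), O=S(=O)(N(c1ccc(Cl)cn1)S(=O)(=O)C(F)(F)F)C(F)(F)F
Why: In this stereoselective enol triflate formation, proton exchange with residual ketone should funnel the enolates to the conjugated dienolate by loss of the doubly activated C9–H, 1,3-allylic strain places the branched isopropenyl group cis to oxygen and the C11 chain cis to C1, and O-sulfonylation at low temperature outruns attack on the hindered neopentylic bromide.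

Step 9
Reactants: 17 dienyl triflate
Product: 18 (3R,6E,10R)-3-bromo-10-(tert-butyldimethylsilyloxy)-2,2,6,10-tetramethyl-7-(prop-1-en-2-yl)dodeca-6,11-dienenitrile
Conditions: MeZnCl, PdCl2(dppf) (5 mol %), THF, 40 °C
Reagents that add atoms: methylzinc chloride, C[Zn]Cl
Why: In the Negishi coupling, oxidative addition of zerovalent palladium into the C10–O bond, transmetalation and reductive elimination all proceed with retention, so C20 ends cis to C8 and the tether carbon C1 trans to it, while the unactivated secondary bromide, the nitrile and the silyl ether are inert to this catalyst.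

Step 10
Reactants: 18 diene nitrile
Product: 20 (3R,6E,10R)-3-bromo-10-(tert-butyldimethylsilyloxy)-2,2,6,10-tetramethyl-7-(prop-1-en-2-yl)dodeca-6,11-dienal, via N-aluminated aldimine 19 (not isolated)
Conditions: iBu2AlH, toluene, −78 → −40 °C; then aq. potassium sodium tartrate
Reagents that add atoms: water, O
Why: Partial nitrile reduction works because iBu2AlH adds only once and the N-aluminated aldimine survives until hydrolysis, which gives the non-enolisable C5 aldehyde without touching bromide, diene or silyl ether.

Step 11
Reactants: 21 diethylphosphonoacetic acid; 22 (R)-4-benzyl-2-oxazolidinone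
Product: 23 (R)-4-benzyl-3-[(diethoxyphosphoryl)acetyl]-2-oxazolidinone
Conditions: DCC, DMAP (cat.), CH2Cl2, 0 °C → rt
Reagents that add atoms: none
Why: Steglich-type carbodiimide activation with DMAP catalysis N-acylates the oxazolidinone under neutral conditions and gives the phosphonate that delivers the activating carbonyl group together with the chiral auxiliary.

Step 12
Reactants: 20 diene aldehyde; 23 phosphonate imide
Product: 24 (R)-4-benzyl-3-[(2E,5R,8E,12R)-5-bromo-12-(tert-butyldimethylsilyloxy)-4,4,8,12-tetramethyl-9-(prop-1-en-2-yl)tetradeca-2,8,13-trienoyl]-2-oxazolidinone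
Conditions: LiCl, iPr2NEt, MeCN, rt
Reagents that add atoms: none
Why: The Horner–Wadsworth–Emmons olefination with LiCl and an amine base is mild enough for the β-bromo aldehyde, and the stabilised phosphonate anion together with the bulky α-quaternary aldehyde should give the E-configured C5=C6 enimide.

Step 13
Reactants: 24 trienimide
Product: 25 (3R,5S,6R,10R,13R)-3-bromo-13-(tert-butyldimethylsilyloxy)labda-8,14-diene carrying the (R)-4-benzyl-2-oxooxazolidine-3-carbonyl group on C6
Conditions: Me2AlCl (2 equiv), CH2Cl2, −40 → 0 °C; aq. potassium sodium tartrate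
Reagents that add atoms: none
Why: Two equivalents of Me2AlCl convert the imide into a cationic AlMe2 chelate with the enoyl group locked s-cis, and the s-cis C7=C8–C9=C10 diene then adds suprafacially across C5=C6 in one concerted, asynchronous [4+2] event that forms C5–C10 and C6–C7 and moves the π bond to C8=C9. The closest known reaction type is the Lewis-acid-promoted intramolecular Diels–Alder reaction of (2E,8E)-2,8,10-trienoyl oxazolidinones to trans-fused decalins. Ring A closes through the saturated four-carbon tether C1–C4 (type 1 connection at the diene terminus C10) in a chair with the C3 bromine equatorial, and ring B closes as the new cyclohexene. C5 is set by the auxiliary, whose benzyl group blocks one face of the chelated enimide so that C10 bonds to the opposite face; C10 follows from the E geometry of C9=C10 (C1 outside, C20 inside) together with the endo orientation of the acyl group, which puts H5 and C20 anti (trans-decalin); C6 follows from the E geometry of C5=C6 and is erased in step 15. The step needs endo over exo selectivity, secured by the strong endo preference of the cationic dienophile and by the clash of the C4 methyl groups with the C9 chain in the exo mode, and a facial selectivity that matches the preset C3 centre, secured because the face left open by the (R)-auxiliary is the one that keeps bromine equatorial. It also needs chemoselectivity, which holds because the C14=C15 vinyl group is neither activated nor within reach and because the low temperature and the proton-scavenging Al–Me bonds protect the diene and the tertiary allylic silyl ether.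

Step 14
Reactants: 25 cycloadduct
Product: 27 (3R,5S,6R,10R,13R)-3-bromo-13-(tert-butyldimethylsilyloxy)labda-8,14-diene-6-carboxylic acid, via peroxy acid 26 (not isolated)
Conditions: H2O2, LiOH, THF/H2O, 0 °C; then aq. Na2SO3; then HCl to pH 3
Reagents that add atoms: hydrogen peroxide, OO
Why: In the hydroperoxide imide cleavage the small, highly nucleophilic hydroperoxide anion attacks the exocyclic carbonyl group even when it is hindered, the auxiliary is released intact, and sulfite reduces the percarboxylate before acidification so that C8=C9 is not epoxidised.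

Step 15
Reactants: 27 C6 carboxylic acid
Product: 29 (3R,5S,10R,13R)-3-bromo-13-(tert-butyldimethylsilyloxy)labda-8,14-diene, via thiohydroxamate ester 28 (not isolated)
Conditions: 1-hydroxypyridine-2(1H)-thione, DCC, CH2Cl2, dark, 0 °C → rt; then t-BuSH, toluene, tungsten lamp, 10 °C
Reagents that add atoms: none
Why: In the Barton reductive decarboxylation the thiohydroxamate ester fragments under visible light to the secondary C6 radical, which takes a hydrogen atom from the thiol faster than it can reach any alkene, and since no tin hydride is present the C3–Br bond survives while the temporary C6 stereocentre disappears.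

Step 16
Reactants: 29 silyl ether of the target
Product: 30 (3R,5S,10R,13R)-3-bromolabda-8,14-dien-13-ol (target)
Conditions: Bu4NF, THF, 45 °C
Reagents that add atoms: none
Why: Fluoride-mediated desilylation cleaves the Si–O bond under non-acidic conditions that spare the ionisable tertiary allylic alcohol, and the equatorial neopentylic bromide has no antiperiplanar hydrogen for E2 elimination.

Compound list
1 | (R)-(−)-linalool | C=C[C@](C)(O)CCC=C(C)C | starting material
2 | (R)-linalool tert-butyldimethylsilyl ether | C=C[C@](C)(O[Si](C)(C)C(C)(C)C)CCC=C(C)C | intermediate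
3 | (3R)-3-(tert-butyldimethylsilyloxy)-6-chloro-3,7-dimethylocta-1,7-diene, both C6 epimers | C=C[C@](C)(O[Si](C)(C)C(C)(C)C)CCC(Cl)C(C)=C | intermediate
4 | isobutyronitrile | CC(C)C#N | starting material
5 | allyl bromide | C=CCBr | starting material
6 | lithiated isobutyronitrile | [Li]C(C)(C)C#N | intermediate
7 | 2,2-dimethylpent-4-enenitrile | C=CCC(C)(C)C#N | intermediate
8 | ozonide of 7 (3-substituted 1,2,4-trioxolane) | N#CC(C)(C)CC1OCOO1 | intermediate
9 | 2,2-dimethyl-4-oxobutanenitrile | O=CCC(C)(C)C#N | intermediate
10 | N-methoxy-N-methyl-2-(triphenylphosphoranylidene)acetamide | CON(C)C(=O)C=P(c1ccccc1)(c1ccccc1)c1ccccc1 | starting material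
11 | (S)-3-bromo-2,2-dimethyl-4-oxobutanenitrile | O=C[C@@H](Br)C(C)(C)C#N | intermediate
12 | (2E,4R)-4-bromo-5-cyano-N-methoxy-N,5-dimethylhex-2-enamide | CON(C)C(=O)/C=C/[C@@H](Br)C(C)(C)C#N | intermediate
13 | (4R)-4-bromo-5-cyano-N-methoxy-N,5-dimethylhexanamide | CON(C)C(=O)CC[C@@H](Br)C(C)(C)C#N | intermediate
14 | allylic Grignard reagent from 3 | C=C[C@](C)(O[Si](C)(C)C(C)(C)C)CCC=C(C)C[Mg]Cl | intermediate
15 | β,γ-unsaturated ketone (3R,10R), both C7 epimers | C=C[C@](C)(O[Si](C)(C)C(C)(C)C)CCC(C(C)=C)C(=O)CC[C@@H](Br)C(C)(C)C#N | intermediate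
16 | potassium dienolate of 15 | C=C[C@](C)(O[Si](C)(C)C(C)(C)C)CC/C(C(C)=C)=C(/[O-])CC[C@@H](Br)C(C)(C)C#N.[K+] | intermediate
17 | (3R,6Z,10R)-dienyl triflate | C=C[C@](C)(O[Si](C)(C)C(C)(C)C)CC/C(C(C)=C)=C(/OS(=O)(=O)C(F)(F)F)CC[C@@H](Br)C(C)(C)C#N | intermediate
18 | (3R,6E,10R)-diene nitrile | C=C[C@](C)(O[Si](C)(C)C(C)(C)C)CC/C(C(C)=C)=C(/C)CC[C@@H](Br)C(C)(C)C#N | intermediate
19 | N-(diisobutylaluminio) aldimine of 20 | C=C[C@](C)(O[Si](C)(C)C(C)(C)C)CC/C(C(C)=C)=C(/C)CC[C@@H](Br)C(C)(C)C=N[Al](CC(C)C)CC(C)C | intermediate
20 | (3R,6E,10R)-diene aldehyde | C=C[C@](C)(O[Si](C)(C)C(C)(C)C)CC/C(C(C)=C)=C(/C)CC[C@@H](Br)C(C)(C)C=O | intermediate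
21 | diethylphosphonoacetic acid | CCOP(=O)(CC(=O)O)OCC | starting material
22 | (R)-4-benzyl-2-oxazolidinone | O=C1N[C@H](Cc2ccccc2)CO1 | starting material
23 | (R)-4-benzyl-3-[(diethoxyphosphoryl)acetyl]-2-oxazolidinone | CCOP(=O)(OCC)CC(=O)N1[C@H](Cc2ccccc2)COC1=O | intermediate
24 | (2E,5R,8E,12R)-trienimide | C=C[C@](C)(O[Si](C)(C)C(C)(C)C)CC/C(C(C)=C)=C(/C)CC[C@@H](Br)C(C)(C)/C=C/C(=O)N1[C@H](Cc2ccccc2)COC1=O | intermediate
25 | Diels–Alder adduct (3R,5S,6R,10R,13R) | C=C[C@](C)(O[Si](C)(C)C(C)(C)C)CCC1=C(C)C[C@@H](C(=O)N3[C@H](Cc4ccccc4)COC3=O)[C@@H]2C(C)(C)[C@H](Br)CC[C@@]12C | intermediate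
26 | C6 peroxy acid | C=C[C@](C)(O[Si](C)(C)C(C)(C)C)CCC1=C(C)C[C@@H](C(=O)OO)[C@@H]2C(C)(C)[C@H](Br)CC[C@@]12C | intermediate
27 | C6 carboxylic acid | C=C[C@](C)(O[Si](C)(C)C(C)(C)C)CCC1=C(C)C[C@@H](C(=O)O)[C@@H]2C(C)(C)[C@H](Br)CC[C@@]12C | intermediate
28 | thiohydroxamate ester of 27 | C=C[C@](C)(O[Si](C)(C)C(C)(C)C)CCC1=C(C)C[C@@H](C(=O)ON3C=CC=CC3=S)[C@@H]2C(C)(C)[C@H](Br)CC[C@@]12C | intermediate
29 | tert-butyldimethylsilyl ether of the target | C=C[C@](C)(O[Si](C)(C)C(C)(C)C)CCC1=C(C)CC[C@@H]2C(C)(C)[C@H](Br)CC[C@@]12C | intermediate
30 | (3R,5S,10R,13R)-3-bromolabda-8,14-dien-13-ol | C=C[C@](C)(O)CCC1=C(C)CC[C@@H]2C(C)(C)[C@H](Br)CC[C@@]12C | target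

Total step count: 16. Longest linear sequence: 13 steps (steps 3–10 and 12–16). Steps 1–2 and step 11 are convergent branches.

**Steps most likely to fail**

First, step 13.
- The cycloaddition may stall. The diene must reach the s-cis form with C20 inside, and the leading bond joins a neopentylic carbon to a fully substituted one.
- Long exposure to the Lewis acid could then ionise the tertiary allylic silyl ether or oligomerise the diene.
- The fallback replaces Lewis acid and auxiliary by covalent iminium activation and sets out from aldehyde 20.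
- A Horner–Wadsworth–Emmons reaction with diethyl cyanomethylphosphonate should give the (E)-unsaturated nitrile F1, and iBu2AlH should give the (E)-enal F2.
- The trifluoroacetate salt of (2R,5R)-5-benzyl-2-tert-butyl-3-methylimidazolidin-4-one in wet MeCN should then catalyse the intramolecular Diels–Alder reaction to the C6 carbaldehyde F3. The benzyl group of the catalyst takes over the facial control.
- A Tsuji–Wilkinson decarbonylation with RhCl(PPh3)3 in hot toluene removes the formyl group, and the route is rejoined at 29.

Second, step 8.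
- Deprotonation may take place at C1 instead of C9.
- A C1 enolate may displace the γ-bromide with cyclopropane formation.
- Control of the enolate geometry may be poor.
- The fallback avoids enolates altogether and sets out from amide 13.
- MeMgBr at −78 °C should give the methyl ketone F4, which already holds C20. Grignard reagent 14 should add to it through its γ-carbon to give the tertiary homoallylic alcohol F5.
- Dehydration with methyl N-(triethylammoniosulfonyl)carbamate should favour loss of the allylic C9–H and give the conjugated diene as 18 together with its geometric isomer F6.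
- F6 is removed by chromatography. If carried on, it stays behind in step 13, because a tether cis to C8 cannot reach the trans-fused transition state. The route is rejoined at 18.

Third, step 5.
- Enolisation of the α-bromo aldehyde during a slow olefination of the hindered carbonyl group may erode the enantiomeric purity at C3.
- The fallback changes the chain extension from olefination and reduction to a polar displacement and sets out from aldehyde 9.
- After the same bromination, a NaBH4 quench at −40 °C should give the configurationally stable bromohydrin F7. Tf2O with 2,6-lutidine should give the primary triflate F8.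
- The lithium enolate of N-methoxy-N-methylacetamide should displace the triflate at −78 °C without touching the neopentylic bromide. The route is rejoined at 13, and step 6 is no longer needed.

Further compounds
F1 | step 13 | (2E,5R,8E,12R)-5-bromo-12-(tert-butyldimethylsilyloxy)-4,4,8,12-tetramethyl-9-(prop-1-en-2-yl)tetradeca-2,8,13-trienenitrile | C=C[C@](C)(O[Si](C)(C)C(C)(C)C)CC/C(C(C)=C)=C(/C)CC[C@@H](Br)C(C)(C)/C=C/C#N
F2 | step 13 | (2E,5R,8E,12R)-5-bromo-12-(tert-butyldimethylsilyloxy)-4,4,8,12-tetramethyl-9-(prop-1-en-2-yl)tetradeca-2,8,13-trienal | C=C[C@](C)(O[Si](C)(C)C(C)(C)C)CC/C(C(C)=C)=C(/C)CC[C@@H](Br)C(C)(C)/C=C/C=O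
F3 | step 13 | (3R,5S,6R,10R,13R)-3-bromo-13-(tert-butyldimethylsilyloxy)labda-8,14-diene-6-carbaldehyde | C=C[C@](C)(O[Si](C)(C)C(C)(C)C)CCC1=C(C)C[C@@H](C=O)[C@@H]2C(C)(C)[C@H](Br)CC[C@@]12C
F4 | step 8 | (R)-3-bromo-2,2-dimethyl-6-oxoheptanenitrile | CC(=O)CC[C@@H](Br)C(C)(C)C#N
F5 | step 8 | (3R,10R)-3-bromo-10-(tert-butyldimethylsilyloxy)-6-hydroxy-2,2,6,10-tetramethyl-7-(prop-1-en-2-yl)dodec-11-enenitrile, mixture at C6 and C7 | C=C[C@](C)(O[Si](C)(C)C(C)(C)C)CCC(C(C)=C)C(C)(O)CC[C@@H](Br)C(C)(C)C#N
F6 | step 8 | (3R,6Z,10R) geometric isomer of 18 | C=C[C@](C)(O[Si](C)(C)C(C)(C)C)CC/C(C(C)=C)=C(\C)CC[C@@H](Br)C(C)(C)C#N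
F7 | step 5 | (S)-3-bromo-4-hydroxy-2,2-dimethylbutanenitrile | OC[C@@H](Br)C(C)(C)C#N
F8 | step 5 | (S)-2-bromo-3-cyano-3-methylbutyl trifluoromethanesulfonate | O=S(=O)(OC[C@@H](Br)C(C)(C)C#N)C(F)(F)F
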